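The rate constants are invented.

A neighbour of this flask, charged with 0.40 mM of precatalyst, is taken up at the end; the flask itself comes first.

left-handed substrate 20 mM; solid reagent 20.0 mM; precatalyst 0.16 mM; right-handed substrate 20 mM; time 15 min

    free catalyst + left-handed substrate ⇌ catalyst intermediate A (K1 = 17.3 M⁻¹, k1 = 766 M⁻¹ s⁻¹)
    solid reagent ⇌ partner, rate k2*(cs2 - [partner]) while solid is left; crystals form when [partner] > cs2 (cs2 = 11 mM, k2 = 0.00869 s⁻¹)
    partner + precatalyst → free catalyst + spent reagent (k3 = 0.884 M⁻¹ s⁻¹)
    partner + catalyst intermediate B → free catalyst + right-handed product (k4 = 4.03 M⁻¹ s⁻¹)
    partner + catalyst intermediate A → free catalyst + left-handed product (k5 = 68.2 M⁻¹ s⁻¹)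
    free catalyst + right-handed substrate ⇌ catalyst intermediate B (K6 = 19.3 M⁻¹, k6 = 1790 M⁻¹ s⁻¹)

- free catalyst is single-handed; left-handed substrate and right-handed substrate are mirror images of each other, charged as a racemate, each of them at the stated concentration
- solid reagent is a solid; its amount is given per volume of the solution
- at the start none of the solid reagent is in solution
- run time (flask): 15 min

- blue: doubling the dissolution coefficient of step 2, all else as stated
- ochre: doubling the amount of precatalyst, all else as stated
- green: doubling the solubility in step 2, all else as stated

- left-handed product at 15 min, in percent of the left-handed substrate and right-handed substrate together charged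
- the change that raises the amount of left-handed product at 15 min, in percent of the left-handed substrate and right-handed substrate together charged most ("none" if none brings more than 2 percentage points) (blue / ochre / green / none)
- amount of left-handed product at 15 min, in percent of the left-handed substrate and right-handed substrate together charged, after ochre

The two mirror-image substrates compete for one single-handed free catalyst, and a dissolved partner turns whichever intermediate it meets into product. If binding stands at equilibrium, the intermediates stand in the ratio of their binding constants and are consumed by their own onward steps, so s = 17.3 M⁻¹ × 68.2 M⁻¹ s⁻¹ / (19.3 M⁻¹ × 4.03 M⁻¹ s⁻¹) = 15.2, where s is the selectivity factor, the rate of left-handed product over that of right-handed product at equal substrate concentrations.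

The second way follows one molecule and makes no assumption of equilibrium. At equal concentrations free catalyst takes up the two substrates in the ratio 0.428, left to right. With partner taken at its solubility, the highest it reaches by dissolving, catalyst intermediate A goes on with a chance of 1.67% per visit and catalyst intermediate B with 0.0478%, and otherwise each falls back. These forks multiply to 14.9. The equilibrium way cheats slightly, since it ignores the leak through the onward step, but falling back is much faster, at 44.3 s⁻¹ against 0.750 s⁻¹ for catalyst intermediate A, so the two ways agree closely.

At the start, then, 93.8% of the product should be left-handed. Later, as long as binding stands at equilibrium, with free catalyst and partner common to both rates, the unbound fraction of right-handed substrate remaining should equal the unbound fraction of left-handed substrate remaining raised to the power 0.0658. This reckoning gives the split and not the pace, so it stops short of a value for y.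

The forecast puts y at 25.5% (range 22% to 29%) and 33% after ochre (range 28% to 37%), and it names ochre as the best change, while granting that “ochre over green is a narrow call”. The simulation gives y = 25.8% and, after ochre, 34.6%, with ochre the best change at a gain of 8.8 percentage points, against 5.1 points for green and 2.2 points for blue.

In this flask 48% of the charged left-handed substrate remains unbound at 15.0 min, and the power rule gives 95.3% of the charged right-handed substrate unbound, where the flask keeps 95%. The neighbour with 0.40 mM of precatalyst reaches 36.6% of left-handed product and keeps 27% of its left-handed substrate unbound. The same power applied to that neighbour gives 91.7% of its charged right-handed substrate unbound, and the neighbour keeps 91%.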